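**Plan**

- Retrosynthesis: the two gallate esters and all benzyl ethers come off last. Before that, both C3–O bonds and both C2–H bonds in ring C of the top and of the middle unit are cut, which leads back to a benzylated bis(2-aryl-4H-chromene) carried on C8 of (+)-catechin.
- Each chromene is cut at C3–C4 and O1–C2 into an ortho-hydroxybenzhydrol (ortho-quinone methide precursor) and one α-aryl enamide. The benzhydrols are cut at C4(middle)–C8(bottom) and at C4(top)–C6(middle) into aryllithium/salicylaldehyde pairs.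
- Forward: the top pyran ring is closed first. Desilylation and ortho-formylation then put the future middle C4 next to the only free phenol, para to the top linkage, which fixes the 4→6 bond. Lithiated catechin is added, the middle pyran ring is closed, and the key step, galloylation and hydrogenolysis finish; ring C of the bottom unit comes intact from catechin.
- Stereochemistry: C2/C3 of the bottom unit from (+)-catechin; C4 of the top and middle units from a chiral phosphoric acid; C2 and C3 of both upper units from the key step.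
- Enabling feature: in ring C of the top and of the middle unit, H2 and O3 sit on opposite faces and O3 is trans to the C4 aryl group (2,3-cis-3,4-trans). This is the pattern that anti addition of oxygen and hydride to a C2=C3 enol ether gives when the C4 aryl blocks one face.

Key step: step 14

Remark: whichever antipode of the phosphoric acid delivers the C4 configuration shown is used in steps 6 and 13; the sense is checked on the first chromene.

**Route**

Step 1
Reactants: 1 2,4,6-trihydroxybenzaldehyde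
Product: 2 2,4-bis(benzyloxy)-6-hydroxybenzaldehyde
Conditions: BnBr (2.05 equiv), K2CO3 (2.1 equiv), DMF, 0 °C → rt
Reagents that add atoms: benzyl bromide, BrCc1ccccc1
Why: Williamson etherification in which the hydroxyl para to the formyl group and one ortho hydroxyl are benzylated while the second ortho hydroxyl, locked in a hydrogen bond to the aldehyde, stays free, the usual selectivity of 2,4,6-trihydroxyaryl carbonyl compounds.

Step 2
Reactants: 3 3,5-bis(benzyloxy)phenol
Product: 4 [3,5-bis(benzyloxy)phenoxy]triisopropylsilane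
Conditions: i-Pr3SiCl, imidazole, DMF, rt
Reagents that add atoms: chlorotriisopropylsilane, CC(C)[Si](Cl)(C(C)C)C(C)C
Why: Imidazole-promoted silylation of the phenol; the bulky silyl ether is a poor metalation director that shields its own ortho positions and is later removable by fluoride without touching benzyl ethers.

Step 3
Reactants: 4 [3,5-bis(benzyloxy)phenoxy]triisopropylsilane; 2 2,4-bis(benzyloxy)-6-hydroxybenzaldehyde
Product: 6 racemic [2,4-bis(benzyloxy)-6-hydroxyphenyl][2,6-bis(benzyloxy)-4-(triisopropylsilyloxy)phenyl]methanol, via aryllithium 5 (not isolated)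
Conditions: 4 (1.3 equiv), n-BuLi, THF, 0 °C, 1 h; then 2 predeprotonated with NaH (THF, 0 °C), −78 → 0 °C; H2O
Reagents that add atoms: none
Why: Directed ortho-metalation at the carbon flanked by the two benzyloxy groups (kept short at 0 °C so that benzylic deprotonation does not compete) followed by 1,2-addition of the aryllithium to the aldehyde of the preformed sodium phenoxide; the carbinol centre forms racemic and is erased when the quinone methide is generated in step 6.

Step 4
Reactants: 7 1-[3,4-bis(benzyloxy)phenyl]ethan-1-one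
Product: 8 (1E)-1-[3,4-bis(benzyloxy)phenyl]ethan-1-one oxime
Conditions: NH2OH·HCl, NaOAc, EtOH, 70 °C
Reagents that add atoms: hydroxylamine hydrochloride, NO.Cl
Why: Condensation of the aryl methyl ketone with hydroxylamine gives the oxime, the E isomer being favoured because the hydroxyl avoids the aryl group.

Step 5
Reactants: 8 (1E)-1-[3,4-bis(benzyloxy)phenyl]ethan-1-one oxime
Product: 9 N-{1-[3,4-bis(benzyloxy)phenyl]ethenyl}acetamide
Conditions: Fe powder, Ac2O, AcOH, toluene, 70 °C
Reagents that add atoms: acetic anhydride, CC(=O)OC(C)=O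
Why: Iron-mediated reductive acylation of a ketoxime, in which O-acetylation, N–O cleavage by zerovalent iron, N-acetylation and tautomerisation give the α-aryl enamide.

Step 6
Reactants: 6 racemic benzhydrol; 9 N-{1-[3,4-bis(benzyloxy)phenyl]ethenyl}acetamide
Product: 11 (4S)-5,7-bis(benzyloxy)-2-[3,4-bis(benzyloxy)phenyl]-4-[2,6-bis(benzyloxy)-4-(triisopropylsilyloxy)phenyl]-4H-chromene, via N-acetyl aminal 10 (not isolated)
Conditions: 3,3'-bis(2,4,6-triisopropylphenyl)-1,1'-binaphthalene-2,2'-diyl hydrogen phosphate (10 mol %, antipode chosen for the 4S configuration), 9 (1.3 equiv), 4 Å MS, CHCl3, 0 °C → rt; then pyridinium p-toluenesulfonate (20 mol %), 45 °C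
Reagents that add atoms: none
Why: Chiral phosphoric acid-catalysed formal [4+2] annulation of an ortho-quinone methide with an enamide: the acid ionises the benzhydrol, holds the quinone methide oxygen and the enamide N–H in one hydrogen-bonded assembly so that the enamide CH2 adds to a single enantiotopic face of the methide carbon (this sets C4), the N-acyliminium ion is closed by the phenol oxygen, and mild acid then expels acetamide to leave the 2-aryl enol ether.

Step 7
Reactants: 11 silyl-protected 4H-chromene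
Product: 12 3,5-bis(benzyloxy)-4-{(4S)-5,7-bis(benzyloxy)-2-[3,4-bis(benzyloxy)phenyl]-4H-chromen-4-yl}phenol
Conditions: Bu4NF (1.1 equiv), AcOH (1.1 equiv), THF, 0 °C
Reagents that add atoms: none
Why: Fluoride cleaves the aryl silyl ether (Si–F bond formation) under acetic acid buffering, conditions that leave benzyl ethers, the enol ether and the C4–H centre alone.

Step 8
Reactants: 12 chromenyl phenol
Product: 13 2,4-bis(benzyloxy)-3-{(4R)-5,7-bis(benzyloxy)-2-[3,4-bis(benzyloxy)phenyl]-4H-chromen-4-yl}-6-hydroxybenzaldehyde (same arrangement at C4 as in 12; only the descriptor changes)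
Conditions: MgCl2, Et3N, (CH2O)n, THF, 65 °C; pH 5 buffer work-up
Reagents that add atoms: paraformaldehyde (as formaldehyde), C=O
Why: Casnati–Skattebøl ortho-formylation: the magnesium phenoxide directs formaldehyde to the carbon next to the free hydroxyl and a second formaldehyde oxidises the hydroxymethyl group by hydride transfer, so only this ring reacts and, its two ortho carbons being equivalent, the aldehyde ends up para to the chromenyl group.

Step 9
Reactants: 14 (+)-catechin
Product: 15 (2R,3S)-5,7-bis(benzyloxy)-2-[3,4-bis(benzyloxy)phenyl]-3,4-dihydro-2H-chromen-3-ol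
Conditions: BnBr (4.4 equiv), K2CO3, DMF, 0 °C → rt
Reagents that add atoms: benzyl bromide, BrCc1ccccc1
Why: Williamson benzylation of the four phenols with a carbonate base too weak to deprotonate the secondary alcohol; C2 and C3 are untouched.

Step 10
Reactants: 15 tetra-O-benzylcatechin
Product: 16 (2R,3S)-8-bromo-5,7-bis(benzyloxy)-2-[3,4-bis(benzyloxy)phenyl]-3,4-dihydro-2H-chromen-3-ol
Conditions: NBS (1.0 equiv), CH2Cl2, −78 °C → rt
Reagents that add atoms: N-bromosuccinimide, O=C1CCC(=O)N1Br
Why: Electrophilic aromatic bromination, which in 5,7-dialkoxyflavans is known to go to C8 (ortho to the ring oxygen) in preference to C6, which is flanked by two benzyloxy groups.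

Step 11
Reactants: 16 8-bromo-tetra-O-benzylcatechin
Product: 17 (2R,3S)-8-bromo-3,5,7-tris(benzyloxy)-2-[3,4-bis(benzyloxy)phenyl]-3,4-dihydro-2H-chromene
Conditions: NaH, BnBr, DMF, 0 °C → rt
Reagents that add atoms: benzyl bromide, BrCc1ccccc1
Why: Williamson etherification of the secondary alkoxide protects the 3-hydroxyl as a benzyl ether so that it survives to the end as the only non-acylated alcohol; no stereocentre is involved.

Step 12
Reactants: 17 8-bromo-penta-O-benzylcatechin; 13 chromenyl salicylaldehyde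
Product: 19 middle benzhydrol (mixture of carbinol epimers), via aryllithium 18 (not isolated)
Conditions: 17 (1.5 equiv), n-BuLi, THF, −78 °C; then 13 predeprotonated with NaH (THF, 0 °C), −78 → −40 °C; H2O
Reagents that add atoms: none
Why: Bromine–lithium exchange at −78 °C gives the C8 aryllithium, which adds to the aldehyde of the preformed sodium phenoxide (1,2-addition) faster than it deprotonates C4–H; the new carbinol centre forms as a mixture of epimers and is erased in step 13.

Step 13
Reactants: 19 middle benzhydrol; 9 N-{1-[3,4-bis(benzyloxy)phenyl]ethenyl}acetamide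
Product: 21 benzylated bis(4H-chromene) on C8 of penta-O-benzylcatechin (top 4R; middle 4R; bottom 2R,3S), via N-acetyl aminal 20 (not isolated)
Conditions: 3,3'-bis(2,4,6-triisopropylphenyl)-1,1'-binaphthalene-2,2'-diyl hydrogen phosphate (10 mol %, antipode chosen for 4R in the middle unit), 9 (1.5 equiv), 4 Å MS, CHCl3, 0 °C → rt; then pyridinium p-toluenesulfonate (20 mol %), 45 °C
Reagents that add atoms: none
Why: The same phosphoric acid-catalysed ortho-quinone methide/enamide [4+2] annulation and acetamide elimination as in step 6, now with the quinone methide oxygen on the middle ring; the catalyst is relied on to select the face of the methide carbon and so set C4 of the middle unit (the existing centres are remote), and a minor C4 epimer would be a separable diastereomer.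

Step 14
Reactants: 21 benzylated bis(4H-chromene)
Product: 23 trideca-O-benzyl trimer with free 3-hydroxyls on the top and middle units, via bis-epoxide 22 (not isolated)
Conditions: dimethyldioxirane (2.4 equiv, extracted into CH2Cl2, acetone-free), CH2Cl2, −78 → −40 °C; volatiles removed at −40 °C; then LiBHEt3 (5 equiv), THF, −78 → −40 °C; H2O
Reagents that add atoms: dimethyldioxirane, CC1(C)OO1
Why: Proposed new method: dimethyldioxirane transfers oxygen to each C2=C3 enol ether through a concerted spiro transition state, and LiBHEt3 then opens each 2-aryl-2,3-epoxychroman at the doubly activated C2 (benzylic and acetal-like) by backside hydride attack on a tight, lithium-assisted ion pair, the C3 oxygen leaving as alkoxide. The closest known reaction type is the dioxirane epoxidation of 1-aryl glycals followed by hydride opening at the anomeric carbon with inversion, which has not been run on 2,4-diaryl-4H-chromenes or twice in one molecule. The step closes no lasting ring: the two oxiranes arise by concerted [2+1] oxygen transfer (three-membered closure across C2 and C3) and are cleaved again in the same flask. C3 of the top and of the middle unit is fixed by the face of epoxidation, which is the one opposite the C4 aryl group held pseudoaxial by peri strain with the 5-benzyloxy group, and C2 is fixed by inversion, which puts H2 anti to O3 and hence the catechol ring cis to O3 (2R,3R in both units, 2,3-cis-3,4-trans). The step needs chemoselectivity for the two enol ethers over the many arene rings and benzylic C–H bonds, which their far higher nucleophilicity at −78 °C should secure, and it needs inversion rather than free-cation chemistry (retention at C2 or a 1,2-hydride shift to the 3-ketone), which the acetone-free and acid-free medium, the strongly nucleophilic but non-Lewis-acidic triethylborohydride and the low temperature are meant to secure. The saturated catechin unit has no reactive alkene and is carried through unchanged.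

Step 15
Reactants: 23 diol; 24 3,4,5-tris(benzyloxy)benzoic acid
Product: 25 nonadeca-O-benzyl bis-gallate
Conditions: 24 (3 equiv), N,N'-dicyclohexylcarbodiimide (3 equiv), 4-(dimethylamino)pyridine (1 equiv), CH2Cl2, rt
Reagents that add atoms: none
Why: Steglich esterification (carbodiimide activation with acyl transfer by 4-(dimethylamino)pyridine) of the only two free hydroxyls, the standard way to galloylate benzylated flavan-3-ols; no stereocentre is touched.

Step 16
Reactants: 25 nonadeca-O-benzyl bis-gallate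
Product: 26 target
Conditions: H2 (1 atm), Pd(OH)2/C, THF/MeOH/H2O, rt
Reagents that add atoms: none
Why: Hydrogenolysis of all nineteen benzyl ethers over Pd(OH)2/C under neutral conditions, which leave the gallate esters, the O1–C2 benzylic ethers and the interflavan C–C bonds intact.

**Compound list**

1 | 2,4,6-trihydroxybenzaldehyde | O=Cc1c(O)cc(O)cc1O | starting material

2 | 2,4-bis(benzyloxy)-6-hydroxybenzaldehyde | O=Cc1c(O)cc(OCc2ccccc2)cc1OCc1ccccc1 | intermediate

3 | 3,5-bis(benzyloxy)phenol | Oc1cc(OCc2ccccc2)cc(OCc2ccccc2)c1 | starting material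

4 | [3,5-bis(benzyloxy)phenoxy]triisopropylsilane | CC(C)[Si](Oc1cc(OCc2ccccc2)cc(OCc2ccccc2)c1)(C(C)C)C(C)C | intermediate

5 | [2,6-bis(benzyloxy)-4-(triisopropylsilyloxy)phenyl]lithium | [Li]c1c(OCc2ccccc2)cc(O[Si](C(C)C)(C(C)C)C(C)C)cc1OCc1ccccc1 | intermediate (not isolated)

6 | racemic [2,4-bis(benzyloxy)-6-hydroxyphenyl][2,6-bis(benzyloxy)-4-(triisopropylsilyloxy)phenyl]methanol | OC(c1c(O)cc(OCc2ccccc2)cc1OCc1ccccc1)c1c(OCc2ccccc2)cc(O[Si](C(C)C)(C(C)C)C(C)C)cc1OCc1ccccc1 | intermediate

7 | 1-[3,4-bis(benzyloxy)phenyl]ethan-1-one | CC(=O)c1ccc(OCc2ccccc2)c(OCc2ccccc2)c1 | starting material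

8 | (1E)-1-[3,4-bis(benzyloxy)phenyl]ethan-1-one oxime | C/C(=N\O)c1ccc(OCc2ccccc2)c(OCc2ccccc2)c1 | intermediate

9 | N-{1-[3,4-bis(benzyloxy)phenyl]ethenyl}acetamide | CC(=O)NC(=C)c1ccc(OCc2ccccc2)c(OCc2ccccc2)c1 | intermediate

10 | N-{(4S)-5,7-bis(benzyloxy)-2-[3,4-bis(benzyloxy)phenyl]-4-[2,6-bis(benzyloxy)-4-(triisopropylsilyloxy)phenyl]-3,4-dihydro-2H-chromen-2-yl}acetamide (C2 epimers) | CC(=O)NC1(c7ccc(OCc9ccccc9)c(OCc9ccccc9)c7)C[C@@H](c3c(OCc9ccccc9)cc(O[Si](C(C)C)(C(C)C)C(C)C)cc3OCc9ccccc9)c2c(OCc9ccccc9)cc(OCc9ccccc9)cc2O1 | intermediate (not isolated)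

11 | (4S)-5,7-bis(benzyloxy)-2-[3,4-bis(benzyloxy)phenyl]-4-[2,6-bis(benzyloxy)-4-(triisopropylsilyloxy)phenyl]-4H-chromene | C1(c7ccc(OCc9ccccc9)c(OCc9ccccc9)c7)=C[C@@H](c3c(OCc9ccccc9)cc(O[Si](C(C)C)(C(C)C)C(C)C)cc3OCc9ccccc9)c2c(OCc9ccccc9)cc(OCc9ccccc9)cc2O1 | intermediate

12 | 3,5-bis(benzyloxy)-4-{(4S)-5,7-bis(benzyloxy)-2-[3,4-bis(benzyloxy)phenyl]-4H-chromen-4-yl}phenol | C1(c7ccc(OCc9ccccc9)c(OCc9ccccc9)c7)=C[C@@H](c3c(OCc9ccccc9)cc(O)cc3OCc9ccccc9)c2c(OCc9ccccc9)cc(OCc9ccccc9)cc2O1 | intermediate

13 | 2,4-bis(benzyloxy)-3-{(4R)-5,7-bis(benzyloxy)-2-[3,4-bis(benzyloxy)phenyl]-4H-chromen-4-yl}-6-hydroxybenzaldehyde | C1(c7ccc(OCc9ccccc9)c(OCc9ccccc9)c7)=C[C@@H](c3c(OCc9ccccc9)cc(O)c(C=O)c3OCc9ccccc9)c2c(OCc9ccccc9)cc(OCc9ccccc9)cc2O1 | intermediate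

14 | (+)-catechin, (2R,3S) | O[C@H]1Cc2c(O)cc(O)cc2O[C@@H]1c1ccc(O)c(O)c1 | starting material

15 | (2R,3S)-5,7-bis(benzyloxy)-2-[3,4-bis(benzyloxy)phenyl]-3,4-dihydro-2H-chromen-3-ol | O[C@H]1Cc2c(OCc9ccccc9)cc(OCc9ccccc9)cc2O[C@@H]1c7ccc(OCc9ccccc9)c(OCc9ccccc9)c7 | intermediate

16 | (2R,3S)-8-bromo-5,7-bis(benzyloxy)-2-[3,4-bis(benzyloxy)phenyl]-3,4-dihydro-2H-chromen-3-ol | O[C@H]1Cc2c(OCc9ccccc9)cc(OCc9ccccc9)c(Br)c2O[C@@H]1c7ccc(OCc9ccccc9)c(OCc9ccccc9)c7 | intermediate

17 | (2R,3S)-8-bromo-3,5,7-tris(benzyloxy)-2-[3,4-bis(benzyloxy)phenyl]-3,4-dihydro-2H-chromene | O(Cc9ccccc9)[C@H]1Cc2c(OCc9ccccc9)cc(OCc9ccccc9)c(Br)c2O[C@@H]1c7ccc(OCc9ccccc9)c(OCc9ccccc9)c7 | intermediate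

18 | {(2R,3S)-3,5,7-tris(benzyloxy)-2-[3,4-bis(benzyloxy)phenyl]-3,4-dihydro-2H-chromen-8-yl}lithium | O(Cc9ccccc9)[C@H]1Cc2c(OCc9ccccc9)cc(OCc9ccccc9)c([Li])c2O[C@@H]1c7ccc(OCc9ccccc9)c(OCc9ccccc9)c7 | intermediate (not isolated)

19 | {2,4-bis(benzyloxy)-3-[(4R)-5,7-bis(benzyloxy)-2-(3,4-bis(benzyloxy)phenyl)-4H-chromen-4-yl]-6-hydroxyphenyl}{(2R,3S)-3,5,7-tris(benzyloxy)-2-[3,4-bis(benzyloxy)phenyl]-3,4-dihydro-2H-chromen-8-yl}methanol (carbinol epimers) | C1(c7ccc(OCc9ccccc9)c(OCc9ccccc9)c7)=C[C@@H](c3c(OCc9ccccc9)cc(O)c(C(O)c5c(OCc9ccccc9)cc(OCc9ccccc9)c6c5O[C@H](c7ccc(OCc9ccccc9)c(OCc9ccccc9)c7)[C@@H](OCc9ccccc9)C6)c3OCc9ccccc9)c2c(OCc9ccccc9)cc(OCc9ccccc9)cc2O1 | intermediate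

20 | N-acetyl aminal: as 21, but the middle ring is a 2-acetamido-3,4-dihydro-2H-chromene (4R at C4; C2 epimers); top unit (4R)-4H-chromene; bottom unit (2R,3S) | C1(c7ccc(OCc9ccccc9)c(OCc9ccccc9)c7)=C[C@@H](c3c(OCc9ccccc9)cc4c(c3OCc9ccccc9)[C@H](c5c(OCc9ccccc9)cc(OCc9ccccc9)c6c5O[C@H](c7ccc(OCc9ccccc9)c(OCc9ccccc9)c7)[C@@H](OCc9ccccc9)C6)CC(NC(C)=O)(c7ccc(OCc9ccccc9)c(OCc9ccccc9)c7)O4)c2c(OCc9ccccc9)cc(OCc9ccccc9)cc2O1 | intermediate (not isolated)

21 | bis(4H-chromene): a (4R)-5,7-bis(benzyloxy)-2-[3,4-bis(benzyloxy)phenyl]-4H-chromen-4-yl group at C6 of a (4R)-5,7-bis(benzyloxy)-2-[3,4-bis(benzyloxy)phenyl]-4H-chromene whose C4 is bonded to C8 of (2R,3S)-3,5,7-tris(benzyloxy)-2-[3,4-bis(benzyloxy)phenyl]-3,4-dihydro-2H-chromene | C1(c7ccc(OCc9ccccc9)c(OCc9ccccc9)c7)=C[C@@H](c3c(OCc9ccccc9)cc4c(c3OCc9ccccc9)[C@H](c5c(OCc9ccccc9)cc(OCc9ccccc9)c6c5O[C@H](c7ccc(OCc9ccccc9)c(OCc9ccccc9)c7)[C@@H](OCc9ccccc9)C6)C=C(c7ccc(OCc9ccccc9)c(OCc9ccccc9)c7)O4)c2c(OCc9ccccc9)cc(OCc9ccccc9)cc2O1 | intermediate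

22 | bis(2,3-epoxide) of 21: an oxirane across C2 and C3 of the top and of the middle chromene, both oxirane oxygens on the face opposite the C4 aryl groups | [C@@]12(c7ccc(OCc9ccccc9)c(OCc9ccccc9)c7)O[C@@H]1[C@@H](c3c(OCc9ccccc9)cc4c(c3OCc9ccccc9)[C@H](c5c(OCc9ccccc9)cc(OCc9ccccc9)c6c5O[C@H](c7ccc(OCc9ccccc9)c(OCc9ccccc9)c7)[C@@H](OCc9ccccc9)C6)[C@H]5O[C@@]5(c7ccc(OCc9ccccc9)c(OCc9ccccc9)c7)O4)c3c(OCc9ccccc9)cc(OCc9ccccc9)cc3O2 | intermediate (not isolated)

23 | trideca-O-benzyl trimer with free 3-hydroxyls on the top and middle units and the bottom 3-O benzylated (top 2R,3R,4R; middle 2R,3R,4R; bottom 2R,3S) | O[C@@H]1[C@@H](c3c(OCc9ccccc9)cc4c(c3OCc9ccccc9)[C@H](c5c(OCc9ccccc9)cc(OCc9ccccc9)c6c5O[C@H](c7ccc(OCc9ccccc9)c(OCc9ccccc9)c7)[C@@H](OCc9ccccc9)C6)[C@@H](O)[C@@H](c7ccc(OCc9ccccc9)c(OCc9ccccc9)c7)O4)c2c(OCc9ccccc9)cc(OCc9ccccc9)cc2O[C@@H]1c7ccc(OCc9ccccc9)c(OCc9ccccc9)c7 | intermediate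

24 | 3,4,5-tris(benzyloxy)benzoic acid | OC(=O)c1cc(OCc2ccccc2)c(OCc2ccccc2)c(OCc2ccccc2)c1 | starting material

25 | 23 esterified at both free 3-hydroxyls with 3,4,5-tris(benzyloxy)benzoyl groups (nonadeca-O-benzyl bis-gallate; top 2R,3R,4R; middle 2R,3R,4R; bottom 2R,3S) | O=C(c8cc(OCc9ccccc9)c(OCc9ccccc9)c(OCc9ccccc9)c8)O[C@@H]1[C@@H](c3c(OCc9ccccc9)cc4c(c3OCc9ccccc9)[C@H](c5c(OCc9ccccc9)cc(OCc9ccccc9)c6c5O[C@H](c7ccc(OCc9ccccc9)c(OCc9ccccc9)c7)[C@@H](OCc9ccccc9)C6)[C@@H](OC(=O)c8cc(OCc9ccccc9)c(OCc9ccccc9)c(OCc9ccccc9)c8)[C@@H](c7ccc(OCc9ccccc9)c(OCc9ccccc9)c7)O4)c2c(OCc9ccccc9)cc(OCc9ccccc9)cc2O[C@@H]1c7ccc(OCc9ccccc9)c(OCc9ccccc9)c7 | intermediate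

26 | CNP0112921.1 (top 2R,3R,4S; middle 2R,3R,4R; bottom 2R,3S) | O=C(O[C@@H]1[C@@H](c2c(O)cc3c(c2O)[C@H](c2c(O)cc(O)c4c2O[C@H](c2ccc(O)c(O)c2)[C@@H](O)C4)[C@@H](OC(=O)c2cc(O)c(O)c(O)c2)[C@@H](c2ccc(O)c(O)c2)O3)c2c(O)cc(O)cc2O[C@@H]1c1ccc(O)c(O)c1)c1cc(O)c(O)c(O)c1 | target

**Step count and risks**

Total: 16 steps. Longest linear sequence: 10 steps (3 → 4 → 6 → 11 → 12 → 13 → 19 → 21 → 23 → 25 → 26; the sequence from 1 is equally long).

Step 14 (carries the label). The 2-aryl oxiranes may ionise to the C2 cation before hydride arrives, which opens the way to a 1,2-hydride shift toward the 3-ketone or to hydride delivery with retention at C2; epoxidation of one of the two enol ethers may also be less face-selective than the other.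

Step 13. Slow C–C bond formation at the crowded methide carbon may let the acid protonate the enol ether of the top unit, with capture of that cation by water or enamide, and control by the catalyst over the new centre may be incomplete. The fallback sets out from 13: Boc2O and 4-(dimethylamino)pyridine give the aryl tert-butyl carbonate F1. Aryllithium 18 is added at −78 °C, then enamide 9 and MgBr2·OEt2; on warming, the carbonate migrates to the benzylic alkoxide and is expelled, which generates the same ortho-quinone methide under basic conditions. It is trapped there by 9 in an inverse-electron-demand hetero-Diels–Alder reaction to give aminal 20, and brief treatment with pyridinium p-toluenesulfonate as in step 13 rejoins the route at 21. The C4 epimers are separated at that point, because this variant has no catalyst control; carbinol 19 and its acid-mediated ionisation are bypassed.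

Step 6. Enantioselectivity may erode because the doubly ortho-substituted quinone methide reacts through both geometric isomers or through a loose ion pair. The fallback sets out from 11 of insufficient enantiomeric purity: DDQ in wet CH2Cl2 abstracts hydride from C4 and water adds to the resulting benzopyrylium ion to give the 2H-chromen-2-ol F2, which erases the stereocentre. Chiral phosphoric acid-catalysed transfer hydrogenation with a Hantzsch ester (re-formation of the benzopyrylium phosphate ion pair and 1,4-hydride delivery to C4) then returns to 11. The centre is thus reset by face-selective C–H bond formation on a flat cation instead of by the C–C bond-forming step.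

**Further compounds**

F1 | step 13 | 3,5-bis(benzyloxy)-4-{(4R)-5,7-bis(benzyloxy)-2-[3,4-bis(benzyloxy)phenyl]-4H-chromen-4-yl}-2-formylphenyl tert-butyl carbonate | C1(c7ccc(OCc9ccccc9)c(OCc9ccccc9)c7)=C[C@@H](c3c(OCc9ccccc9)cc(OC(=O)OC(C)(C)C)c(C=O)c3OCc9ccccc9)c2c(OCc9ccccc9)cc(OCc9ccccc9)cc2O1

F2 | step 6 | 5,7-bis(benzyloxy)-2-[3,4-bis(benzyloxy)phenyl]-4-[2,6-bis(benzyloxy)-4-(triisopropylsilyloxy)phenyl]-2H-chromen-2-ol (racemic at C2) | OC1(c7ccc(OCc9ccccc9)c(OCc9ccccc9)c7)C=C(c3c(OCc9ccccc9)cc(O[Si](C(C)C)(C(C)C)C(C)C)cc3OCc9ccccc9)c2c(OCc9ccccc9)cc(OCc9ccccc9)cc2O1
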